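**Retrosynthetic overview**
1. Target 22 ⇐ bis-TIPS ether 21 ⇐ C7-formyl bicycle 18: the C7 prenyl group is grown from a formyl group by two Wittig reactions, so no metathesis touches the geranyl chains.
2. Key disconnection: ring A of the bicyclo[3.3.1]nonane (C1–C2–C3–C4–C5–C9, with the C3 aroyl group and the C1/C5 geranyl groups) is a dearomatized acylphloroglucinol. The whole C6–C7–C8 bridge is removed by cutting C5–C6 and C1–C8 together, which leads to the flat, achiral benzophenone 10 and the six-carbon acetoxy enal 16.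
3. Forward, one enantioselective alkylative dearomatization/double Michael annulation (10 + 16 → 18) closes ring B (C1–C8–C7–C6–C5–C9) and sets C1, C5, C8 (all quaternary) and C7.
4. 10 ⇐ double C-geranylation of benzophenone 8 ⇐ lithiated tris-MOM phloroglucinol 4 + silylated nitrile 2; 16 ⇐ 2-bromoacrolein acetal 11 + acetone 12.
5. Ring order: ring A is bought as phloroglucinol, dearomatized in step 7, and ring B is closed in the same step; no other ring is formed.

Key step: step 7

Abbreviations: geranyl = (2E)-3,7-dimethylocta-2,6-dien-1-yl; TIPS = triisopropylsilyl; MOM = methoxymethyl; locants C1–C9 are those of the bicyclo[3.3.1]nonane, with C1 next to C8.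

Assumption: the target is treated as the drawn 4-hydroxy-2-oxo tautomer, which is (1S,5S,7R) with the C7 prenyl group exo; the cinchonine-derived catalyst of step 7 is assumed to give the (5S) bridgehead, and if the first run shows the opposite sense the pseudo-enantiomeric cinchonidine-derived salt is used instead; 11 is taken as a catalogue compound.

**Step 1**
Reactants: 1 3,4-dihydroxybenzonitrile
Product: 2 3,4-bis(triisopropylsilyloxy)benzonitrile
Conditions: TIPSCl (2.5 equiv), imidazole, DMF, 40 °C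
Reagents that add atoms: chlorotriisopropylsilane, CC(C)[Si](Cl)(C(C)C)C(C)C
Why: Imidazole-mediated O-silylation of both phenols; the bulky TIPS ethers are chosen to survive aryllithium, dilute acid, amide bases and ylides and to leave with fluoride at the end.

**Step 2**
Reactants: 3 phloroglucinol
Product: 4 1,3,5-tris(methoxymethoxy)benzene
Conditions: NaH, MOMCl, DMF, 0 °C → rt
Reagents that add atoms: chloromethyl methyl ether, COCCl
Why: Williamson O-alkylation of the tris-phenoxide with the hard electrophile MOMCl; the MOM groups later direct the ortho-lithiation.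

**Step 3**
Reactants: 4 1,3,5-tris(methoxymethoxy)benzene; 2 3,4-bis(triisopropylsilyloxy)benzonitrile
Product: 8 [3,4-bis(triisopropylsilyloxy)phenyl](2,4,6-trihydroxyphenyl)methanone, via aryllithium 5 (not isolated), via N-H ketimine 6 (not isolated), via tris-MOM ketone 7 (not isolated)
Conditions: n-BuLi, THF, 0 °C; 2, −78 °C → rt; 2 M aq. HCl, THF/MeOH, rt → 45 °C
Reagents that add atoms: water, O
Why: Directed ortho-lithiation between two OMOM groups and single addition of the aryllithium to the nitrile should give the ketimine, which dilute acid hydrolyses to the ketone and then frees from its MOM acetals; aryl TIPS ethers are far more acid-stable than MOM acetals.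

**Step 4**
Reactants: 8 [3,4-bis(triisopropylsilyloxy)phenyl](2,4,6-trihydroxyphenyl)methanone; 9 geranyl bromide
Product: 10 [3,4-bis(triisopropylsilyloxy)phenyl](3,5-digeranyl-2,4,6-trihydroxyphenyl)methanone
Conditions: 9 (2.1 equiv), DBU (2.2 equiv), THF, 0 °C → rt
Reagents that add atoms: none
Why: C-alkylation of the ambident acylphloroglucinolate by the soft allylic bromide at the two free ring carbons (SN2, E geometry retained), a standard C-prenylation/geranylation of acylphloroglucinols; the mono-geranyl product can be resubmitted.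

**Step 5**
Reactants: 11 2-bromo-3,3-diethoxyprop-1-ene; 12 acetone
Product: 15 3-(diethoxymethyl)-2-methylbut-3-en-2-yl acetate, via vinyllithium 13 (not isolated), via lithium alkoxide 14 (not isolated)
Conditions: t-BuLi (2 equiv), Et2O, −78 °C; 12; Ac2O, −78 °C → rt
Reagents that add atoms: acetic anhydride, CC(=O)OC(C)=O
Why: Bromine–lithium exchange gives the α-lithio acrolein acetal, which adds 1,2 to acetone; the lithium tert-alkoxide is acetylated in the same flask.

**Step 6**
Reactants: 15 3-(diethoxymethyl)-2-methylbut-3-en-2-yl acetate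
Product: 16 3-formyl-2-methylbut-3-en-2-yl acetate
Conditions: Amberlyst-15, acetone/H2O, rt
Reagents that add atoms: water, O
Why: Mild heterogeneous acetal hydrolysis should free the enal without ionizing the tertiary acetate.

**Step 7**
Reactants: 10 [3,4-bis(triisopropylsilyloxy)phenyl](3,5-digeranyl-2,4,6-trihydroxyphenyl)methanone; 16 3-formyl-2-methylbut-3-en-2-yl acetate
Product: 18 (1S,5S,7R)-3-[3,4-bis(triisopropylsilyloxy)benzoyl]-1,5-digeranyl-4-hydroxy-8,8-dimethyl-2,9-dioxobicyclo[3.3.1]non-3-ene-7-carbaldehyde (formyl group exo), via dearomatized enal 17 (not isolated)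
Conditions: naphthalene-2,7-diylbis(methylene)-bridged bis(O-allylhydrocinchoninium) dibromide (20 mol%), CsOH·H2O, 4 Å MS, CH2Cl2, −50 °C; aq. NH4Cl wash, then KHMDS (1.3 equiv), THF, 65 °C; aq. HCl work-up
Reagents that add atoms: none
Why: The chiral bis-ammonium cation carries the phloroglucinolate of 10 into CH2Cl2, where a geranyl-bearing ring carbon adds to the CH2 terminus of 16 and the aldehyde enolate expels acetate (Michael addition/E1cB, net SN2′) to give the dearomatized enal 17; in the KHMDS stage the enolate carbon C1 adds to the β,β-dimethyl terminus of that enal and forms the C1–C8 bond. The closest known reaction type is the alkylative dearomatization–annulation of 3,5-diprenyl-2,4,6-trihydroxybenzophenone with this same acetoxy enal, known with KHMDS in hot THF and, enantioselectively, with dimeric Cinchona ammonium salts and CsOH. Ring B (C1–C8–C7–C6–C5–C9) closes by a 6-endo-trig intramolecular Michael addition, driven by formation of the stabilized triketone enolate. C5 is set by the catalyst, which must distinguish the enantiotopic faces at each geranyl-bearing carbon of flat 10 in the first C–C bond formation; C1 follows from C5 because the three-carbon tether reaches only the same ring face; C7 is set under thermodynamic control, the small excess of base equilibrating the formyl group to the exo (equatorial) position of the chair. The step needs C- over O-alkylation and attack at a geranyl-bearing carbon and not at the acyl-bearing one, which the soft enal acceptor, the tight ion pair in a non-polar solvent and the deactivation of the acyl-bearing carbon by the aroyl group should secure, while the hindered aryl TIPS ethers keep the catechol out of play.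

**Step 8**
Reactants: 18 the C7-formyl bicycle
Product: 20 2-{(1S,5S,7S)-3-[3,4-bis(triisopropylsilyloxy)benzoyl]-1,5-digeranyl-4-hydroxy-8,8-dimethyl-2,9-dioxobicyclo[3.3.1]non-3-en-7-yl}acetaldehyde (side chain exo), via methyl enol ether 19 (not isolated)
Conditions: MeOCH2PPh3Cl (3.5 equiv), KHMDS (3.4 equiv), THF, 0 °C → rt; then 2 M aq. HCl, rt
Reagents that add atoms: (methoxymethyl)triphenylphosphonium chloride, COC[P+](c1ccccc1)(c1ccccc1)c1ccccc1.[Cl-]; water, O
Why: Wittig methoxymethylenation and enol-ether hydrolysis (one-carbon homologation); the first equivalent of ylide turns the acidic triketone into its inert enolate, the bridging C9 ketone between two quaternary carbons is too hindered to react, and C7 is no longer epimerizable once the formyl group has reacted.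

**Step 9**
Reactants: 20 the homologated aldehyde
Product: 21 (1S,5S,7R)-3-[3,4-bis(triisopropylsilyloxy)benzoyl]-1,5-digeranyl-4-hydroxy-8,8-dimethyl-7-(3-methylbut-2-en-1-yl)bicyclo[3.3.1]non-3-ene-2,9-dione
Conditions: i-PrPPh3I (3.3 equiv), n-BuLi (3.0 equiv), THF, 0 °C → rt
Reagents that add atoms: isopropyltriphenylphosphonium iodide, CC(C)[P+](c1ccccc1)(c1ccccc1)c1ccccc1.[I-]
Why: Wittig olefination of the aldehyde with the isopropylidene ylide should complete the prenyl group (no alkene geometry to control); the triketone is again protected as its enolate and no free n-BuLi is present.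

**Step 10**
Reactants: 21 the bis-TIPS ether
Product: 22 (1S,5S,7R)-3-(3,4-dihydroxybenzoyl)-1,5-digeranyl-4-hydroxy-8,8-dimethyl-7-(3-methylbut-2-en-1-yl)bicyclo[3.3.1]non-3-ene-2,9-dione (CNP0178719.1)
Conditions: TBAF, AcOH, THF, 0 °C, argon
Reagents that add atoms: none
Why: Fluoride cleavage of the two aryl silyl ethers, buffered with acetic acid so that the catechol is never present as an oxidation-prone dianion; alkenes, enol and stereocentres are untouched.

**Compound list**
1 | 3,4-dihydroxybenzonitrile | N#Cc1ccc(O)c(O)c1 | starting material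
2 | 3,4-bis(triisopropylsilyloxy)benzonitrile | N#Cc1ccc(O[Si](C(C)C)(C(C)C)C(C)C)c(O[Si](C(C)C)(C(C)C)C(C)C)c1 | intermediate
3 | phloroglucinol | Oc1cc(O)cc(O)c1 | starting material
4 | 1,3,5-tris(methoxymethoxy)benzene | COCOc1cc(OCOC)cc(OCOC)c1 | intermediate
5 | [2,4,6-tris(methoxymethoxy)phenyl]lithium | [Li]c1c(OCOC)cc(OCOC)cc1OCOC | intermediate
6 | 1-[3,4-bis(triisopropylsilyloxy)phenyl]-1-[2,4,6-tris(methoxymethoxy)phenyl]methanimine | N=C(c1ccc(O[Si](C(C)C)(C(C)C)C(C)C)c(O[Si](C(C)C)(C(C)C)C(C)C)c1)c1c(OCOC)cc(OCOC)cc1OCOC | intermediate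
7 | [3,4-bis(triisopropylsilyloxy)phenyl][2,4,6-tris(methoxymethoxy)phenyl]methanone | O=C(c1ccc(O[Si](C(C)C)(C(C)C)C(C)C)c(O[Si](C(C)C)(C(C)C)C(C)C)c1)c1c(OCOC)cc(OCOC)cc1OCOC | intermediate
8 | [3,4-bis(triisopropylsilyloxy)phenyl](2,4,6-trihydroxyphenyl)methanone | O=C(c1ccc(O[Si](C(C)C)(C(C)C)C(C)C)c(O[Si](C(C)C)(C(C)C)C(C)C)c1)c1c(O)cc(O)cc1O | intermediate
9 | geranyl bromide, (2E)-1-bromo-3,7-dimethylocta-2,6-diene | CC(C)=CCC/C(C)=C/CBr | starting material
10 | [3,4-bis(triisopropylsilyloxy)phenyl](3,5-digeranyl-2,4,6-trihydroxyphenyl)methanone | O=C(c1ccc(O[Si](C(C)C)(C(C)C)C(C)C)c(O[Si](C(C)C)(C(C)C)C(C)C)c1)c1c(O)c(C/C=C(\C)CCC=C(C)C)c(O)c(C/C=C(\C)CCC=C(C)C)c1O | intermediate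
11 | 2-bromo-3,3-diethoxyprop-1-ene | C=C(Br)C(OCC)OCC | starting material
12 | acetone | CC(C)=O | starting material
13 | (3,3-diethoxyprop-1-en-2-yl)lithium | [Li]C(=C)C(OCC)OCC | intermediate
14 | lithium 3-(diethoxymethyl)-2-methylbut-3-en-2-olate | [Li]OC(C)(C)C(=C)C(OCC)OCC | intermediate
15 | 3-(diethoxymethyl)-2-methylbut-3-en-2-yl acetate | CC(=O)OC(C)(C)C(=C)C(OCC)OCC | intermediate
16 | 3-formyl-2-methylbut-3-en-2-yl acetate | CC(=O)OC(C)(C)C(=C)C=O | intermediate
17 | 2-({(1S)-3-[3,4-bis(triisopropylsilyloxy)benzoyl]-1,5-digeranyl-2,4-dihydroxy-6-oxocyclohexa-2,4-dien-1-yl}methyl)-3-methylbut-2-enal | O=CC(=C(C)C)C[C@]1(C/C=C(\C)CCC=C(C)C)C(=O)C(C/C=C(\C)CCC=C(C)C)=C(O)C(C(=O)c2ccc(O[Si](C(C)C)(C(C)C)C(C)C)c(O[Si](C(C)C)(C(C)C)C(C)C)c2)=C1O | intermediate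
18 | (1S,5S,7R)-3-[3,4-bis(triisopropylsilyloxy)benzoyl]-1,5-digeranyl-4-hydroxy-8,8-dimethyl-2,9-dioxobicyclo[3.3.1]non-3-ene-7-carbaldehyde, formyl exo | CC(C)=CCC/C(C)=C/C[C@]12C[C@@H](C=O)C(C)(C)[C@](C/C=C(\C)CCC=C(C)C)(C(=O)C(C(=O)c3ccc(O[Si](C(C)C)(C(C)C)C(C)C)c(O[Si](C(C)C)(C(C)C)C(C)C)c3)=C1O)C2=O | intermediate
19 | (1S,5S,7S)-3-[3,4-bis(triisopropylsilyloxy)benzoyl]-1,5-digeranyl-4-hydroxy-7-(2-methoxyethenyl)-8,8-dimethylbicyclo[3.3.1]non-3-ene-2,9-dione, E/Z mixture at the enol ether | CC(C)=CCC/C(C)=C/C[C@]12C[C@@H](C=COC)C(C)(C)[C@](C/C=C(\C)CCC=C(C)C)(C(=O)C(C(=O)c3ccc(O[Si](C(C)C)(C(C)C)C(C)C)c(O[Si](C(C)C)(C(C)C)C(C)C)c3)=C1O)C2=O | intermediate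
20 | 2-{(1S,5S,7S)-3-[3,4-bis(triisopropylsilyloxy)benzoyl]-1,5-digeranyl-4-hydroxy-8,8-dimethyl-2,9-dioxobicyclo[3.3.1]non-3-en-7-yl}acetaldehyde | CC(C)=CCC/C(C)=C/C[C@]12C[C@@H](CC=O)C(C)(C)[C@](C/C=C(\C)CCC=C(C)C)(C(=O)C(C(=O)c3ccc(O[Si](C(C)C)(C(C)C)C(C)C)c(O[Si](C(C)C)(C(C)C)C(C)C)c3)=C1O)C2=O | intermediate
21 | (1S,5S,7R)-3-[3,4-bis(triisopropylsilyloxy)benzoyl]-1,5-digeranyl-4-hydroxy-8,8-dimethyl-7-(3-methylbut-2-en-1-yl)bicyclo[3.3.1]non-3-ene-2,9-dione | CC(C)=CCC/C(C)=C/C[C@]12C[C@@H](CC=C(C)C)C(C)(C)[C@](C/C=C(\C)CCC=C(C)C)(C(=O)C(C(=O)c3ccc(O[Si](C(C)C)(C(C)C)C(C)C)c(O[Si](C(C)C)(C(C)C)C(C)C)c3)=C1O)C2=O | intermediate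
22 | (1S,5S,7R)-3-(3,4-dihydroxybenzoyl)-1,5-digeranyl-4-hydroxy-8,8-dimethyl-7-(3-methylbut-2-en-1-yl)bicyclo[3.3.1]non-3-ene-2,9-dione | CC(C)=CCC/C(C)=C/C[C@]12C[C@@H](CC=C(C)C)C(C)(C)[C@](C/C=C(\C)CCC=C(C)C)(C(=O)C(C(=O)c3ccc(O)c(O)c3)=C1O)C2=O | target

**Step count**
Total: 10 steps. Longest linear sequence: 7 steps (1 or 2, then 3, 4, 7, 8, 9, 10).

**Steps most likely to fail**

Step 7. Three processes are the main risks:
- facial discrimination by the ammonium ion pair may be weak or reversed with the bulky bis-silylated substrate;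
- O-alkylation may compete with C-alkylation;
- the endo-formyl epimer may be captured by reversible intramolecular aldol addition to C3, which withdraws material if the retro-aldol in the KHMDS stage is slow.

Fallback: 10 and 16 are combined under the achiral conditions (KHMDS, THF, 65 °C) to give the racemate, that is 18 together with its enantiomer F1. The racemate is condensed with (S)-1-amino-2-(methoxymethyl)pyrrolidine to the diastereomeric hydrazones, the SAMP hydrazone of 18 F2 and the SAMP hydrazone of the enantiomer F3, which are separated by chromatography. Two-phase cleavage of F2 with aqueous oxalic acid returns to the route at 18.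

Step 4. The phenoxide alkylation may give geminal dialkylation at one ring carbon (with dearomatization), O-geranylation, or stop at the mono-geranyl stage.

Fallback: the geranyl groups are installed by aryl-metal chemistry before the ketone is formed. Starting from 4, ortho-lithiation (n-BuLi, THF, 0 °C) and copper-catalysed coupling with 9 (CuBr·SMe2 cat.) should give 2-geranyl-1,3,5-tris(methoxymethoxy)benzene F4. Repeating the operation gives 2,4-digeranyl-1,3,5-tris(methoxymethoxy)benzene F5. A third lithiation at the last ring C–H and addition to nitrile 2 gives the N-H ketimine F6, which is hydrolysed to the tris-MOM ketone F7. Brief methanolic HCl then removes the MOM groups and returns to the route at 10.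

Step 8. During the acidic enol-ether hydrolysis the C4 enol oxygen may add to the C5 geranyl double bond (pyran formation), or the geranyl chains may undergo cation–olefin cyclization; the Wittig reaction may also be slow on the enolate-bearing substrate.

Fallback: an acid-free homologation from 18. Wittig methylenation (Ph3P=CH2, THF) gives the 7-vinyl compound F8. Hydroboration with 9-BBN, which selects the monosubstituted alkene over the trisubstituted geranyl alkenes, followed by NaBO3 oxidation gives the primary alcohol F9. Parikh–Doering oxidation (SO3·pyridine, DMSO, Et3N) returns to the route at 20.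

**Further compounds**
F1 | step 7 | enantiomer of 18, (1R,5R,7S) | CC(C)=CCC/C(C)=C/C[C@@]12C[C@H](C=O)C(C)(C)[C@@](C/C=C(\C)CCC=C(C)C)(C(=O)C(C(=O)c3ccc(O[Si](C(C)C)(C(C)C)C(C)C)c(O[Si](C(C)C)(C(C)C)C(C)C)c3)=C1O)C2=O
F2 | step 7 | (E)-SAMP hydrazone of 18 | CC(C)=CCC/C(C)=C/C[C@]12C[C@@H](/C=N/N4CCC[C@H]4COC)C(C)(C)[C@](C/C=C(\C)CCC=C(C)C)(C(=O)C(C(=O)c3ccc(O[Si](C(C)C)(C(C)C)C(C)C)c(O[Si](C(C)C)(C(C)C)C(C)C)c3)=C1O)C2=O
F3 | step 7 | (E)-SAMP hydrazone of F1 | CC(C)=CCC/C(C)=C/C[C@@]12C[C@H](/C=N/N4CCC[C@H]4COC)C(C)(C)[C@@](C/C=C(\C)CCC=C(C)C)(C(=O)C(C(=O)c3ccc(O[Si](C(C)C)(C(C)C)C(C)C)c(O[Si](C(C)C)(C(C)C)C(C)C)c3)=C1O)C2=O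
F4 | step 4 | 2-geranyl-1,3,5-tris(methoxymethoxy)benzene | COCOc1cc(OCOC)c(C/C=C(\C)CCC=C(C)C)c(OCOC)c1
F5 | step 4 | 2,4-digeranyl-1,3,5-tris(methoxymethoxy)benzene | COCOc1cc(OCOC)c(C/C=C(\C)CCC=C(C)C)c(OCOC)c1C/C=C(\C)CCC=C(C)C
F6 | step 4 | 1-[3,4-bis(triisopropylsilyloxy)phenyl]-1-[3,5-digeranyl-2,4,6-tris(methoxymethoxy)phenyl]methanimine | N=C(c1ccc(O[Si](C(C)C)(C(C)C)C(C)C)c(O[Si](C(C)C)(C(C)C)C(C)C)c1)c1c(OCOC)c(C/C=C(\C)CCC=C(C)C)c(OCOC)c(C/C=C(\C)CCC=C(C)C)c1OCOC
F7 | step 4 | [3,4-bis(triisopropylsilyloxy)phenyl][3,5-digeranyl-2,4,6-tris(methoxymethoxy)phenyl]methanone | O=C(c1ccc(O[Si](C(C)C)(C(C)C)C(C)C)c(O[Si](C(C)C)(C(C)C)C(C)C)c1)c1c(OCOC)c(C/C=C(\C)CCC=C(C)C)c(OCOC)c(C/C=C(\C)CCC=C(C)C)c1OCOC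
F8 | step 8 | 7-vinyl analogue of 18 (vinyl exo) | CC(C)=CCC/C(C)=C/C[C@]12C[C@@H](C=C)C(C)(C)[C@](C/C=C(\C)CCC=C(C)C)(C(=O)C(C(=O)c3ccc(O[Si](C(C)C)(C(C)C)C(C)C)c(O[Si](C(C)C)(C(C)C)C(C)C)c3)=C1O)C2=O
F9 | step 8 | 7-(2-hydroxyethyl) analogue of 18 (side chain exo) | CC(C)=CCC/C(C)=C/C[C@]12C[C@@H](CCO)C(C)(C)[C@](C/C=C(\C)CCC=C(C)C)(C(=O)C(C(=O)c3ccc(O[Si](C(C)C)(C(C)C)C(C)C)c(O[Si](C(C)C)(C(C)C)C(C)C)c3)=C1O)C2=O
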